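The data are calculated from invented constants, and the scatter is random.

At the reading, 5.0 min after the start, the number to watch beside bis adduct is the substrate left, x, as a fraction of its charge. The first addition runs at a constant times [substrate][partner], the second at another constant times [mono adduct][partner]. [Partner] therefore divides out of their ratio, and so does the time. Taking homo dimer as small and integrating that ratio gives bis adduct, as a fraction of the substrate charged, as a curve in x:

bis adduct = 1 − x − (x^s − x)/(1 − s)

Here s, the selectivity factor, is the second constant over the first.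

| flask | substrate | partner | temperature | remark | time |
|---|---|---|---|---|---|
| north-west | 0.33 M | 2.1 M | 75 °C | run made earlier |  |
| north-east | 1.3 M | 2.1 M | 95 °C | run made earlier |  |
| spring | 0.60 M | 2.10 M | 80 °C |  | 5.0 min |
| midnight | 1.2 M | 2.10 M | 110 °C |  | 5.0 min |
| noon | 2.0 M | 2.10 M | 110 °C |  | 5.0 min |
| autumn | 2.0 M | 2.10 M | 80 °C |  | 5.0 min |

| run | time / min | bis adduct / % | substrate / % |
|---|---|---|---|
| north-west | 1.00 | 1.3 | 57.0 |
| north-west | 3.00 | 5.1 | 21.2 |
| north-west | 6.00 | 13.5 | 6.4 |
| north-west | 8.00 | 19.2 | 2.8 |
| north-west | 12.0 | 28.1 | 0.2 |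
| north-west | 15.0 | 33.5 | 0 |
| north-west | 25.0 | 47.4 | 0.4 |
| north-east | 0.417 | 1.5 | 55.1 |
| north-east | 1.00 | 4.7 | 31.4 |
| north-east | 2.00 | 9.7 | 16.6 |
| north-east | 3.00 | 14.0 | 10.8 |
| north-east | 4.00 | 15.7 | 8.2 |
| north-east | 6.00 | 19.9 | 4.7 |
| north-east | 8.00 | 22.4 | 3.4 |

(readings scatter by 0.5 percentage points)

- in percentages every species weighs as the substrate in it: one homo dimer counts as two
- candidate steps: partner <-> dormant form; substrate + partner -> mono adduct + by-product; 2 substrate -> homo dimer; partner + mono adduct -> bis adduct + by-product

* the flasks put in order of amount of bis adduct, in percent of the substrate charged, best first, at 5.0 min (spring / midnight / noon / autumn)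
* the amount of bis adduct, in percent of the substrate charged of the flask you put first, at 5.0 min
* the amount of bis adduct, in percent of the substrate charged of the flask you put last, at 5.0 min

My own reckoning solves the curve for s at the readings taken 8.00 min into the north-west run and 8.00 min into the north-east run:

s at 75 °C = 0.0828

s at 95 °C = 0.107

A straight line of ln s against temperature then gives:

s at 110 °C = 0.129

s at 80 °C = 0.0882

Midnight and noon look nearly the same: one temperature, one partner charge, so one curve. They differ in how far down it each can travel. Beyond one partner per substrate, midnight has 0.900 M spare and noon 0.100 M, so noon should stall at a higher x.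

The forecast gives midnight > noon > spring > autumn, with 26% first and 7% last, and adds: “Noon versus spring is close.”

The flasks give midnight > spring > noon > autumn, with midnight at 31.0%, spring at 14.4%, noon at 12.4% and autumn at 5.67%.

    partner ⇌ dormant form (K = 1.30, k = 0.0117 s⁻¹, Ea = 113 kJ mol⁻¹, ΔH = −30.0 kJ mol⁻¹)
    substrate + partner → mono adduct + by-product (k = 0.0307 M⁻¹ s⁻¹, Ea = 60.0 kJ mol⁻¹)
    2 substrate → homo dimer (k = 7.95 × 10⁻⁶ M⁻¹ s⁻¹, Ea = 98.0 kJ mol⁻¹)
    partner + mono adduct → bis adduct + by-product (k = 0.00410 M⁻¹ s⁻¹, Ea = 77.0 kJ mol⁻¹)
    (constants at 110 °C)

Midnight and noon part by how far their substrate went. Midnight has 2.2% of it left, while noon has 15% left and 2.1% of its own partner charge. On the curve with s = 0.129, these amounts of substrate give 30.2% for midnight and 12.1% for noon, against the 31.0% and 12.4% the flasks hold. Autumn, with s = 0.0882 and 23% of its substrate left, comes out at 5.89% on its own curve, against a simulated 5.67%. Autumn stands low in part because of the falling level of partner: the same run with that fall taken away gives 21.7% of bis adduct instead of 5.67%.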